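**Strategy.** The butenolide is read as a masked furan. Ring atoms C5, O1 and C2 (the alkylidene carbon, the ring oxygen and the lactone carbonyl carbon) are taken from the C2(Me)–O1–C5(OMe) arc of an oxazole. C3=C4, with the acyl side chain and the bromine, comes from an alkyne. A Diels–Alder/retro-Diels–Alder reaction of 5-methoxy-2,4-dimethyloxazole with 1-bromohex-1-yn-3-one joins C2–C3 and C4–C5 in one operation, expels acetonitrile and gives a tetrasubstituted 2-methoxyfuran. Two bromination/dehydrobromination events then unveil the (Z)-bromomethylene lactone, a CBS reduction sets the (R)-carbinol, and acetylation completes the target.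

Key step: step 4

Remark: racemic hex-1-yn-3-ol is sufficient because its carbinol centre is oxidised in step 3; the alanine centre of 1 is likewise lost when the oxazole forms.

**Step 1**
Reactants: 1 methyl N-acetyl-L-alaninate
Product: 2 5-methoxy-2,4-dimethyloxazole
Conditions: P2O5, CHCl3, reflux; then ice-cold aq. NaOH
Reagents that add atoms: none
Why: Cyclodehydration of an N-acyl α-amino ester (Robinson–Gabriel-type closure to a 5-alkoxyoxazole) should occur by attack of the amide oxygen on the activated ester carbonyl and loss of water, the former stereocentre becoming the sp2 carbon C4.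

**Step 2**
Reactants: 3 hex-1-yn-3-ol (racemic)
Product: 4 1-bromohex-1-yn-3-ol (racemic)
Conditions: NBS (1.1 equiv), AgNO3 (0.1 equiv), acetone, rt, dark
Reagents that add atoms: N-bromosuccinimide, O=C1CCC(=O)N1Br
Why: Silver-catalysed electrophilic bromination of a terminal alkyne (silver acetylide intercepted by NBS) should leave the secondary alcohol untouched.

**Step 3**
Reactants: 4 1-bromohex-1-yn-3-ol
Product: 5 1-bromohex-1-yn-3-one
Conditions: Dess–Martin periodinane (1.2 equiv), CH2Cl2, 0 °C to rt
Reagents that add atoms: none
Why: Dess–Martin oxidation of a propargylic alcohol should give the ynone under near-neutral, non-nucleophilic conditions that the electrophilic bromoalkyne tolerates.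

**Step 4**
Reactants: 2 5-methoxy-2,4-dimethyloxazole; 5 1-bromohex-1-yn-3-one
Product: 7 1-(4-bromo-2-methoxy-5-methylfuran-3-yl)butan-1-one, via oxazanorbornadiene adduct 6 (not isolated)
Conditions: 2 (1.3 equiv), PhMe, 90 °C, sealed tube
Reagents that add atoms: none
Why: The electron-rich 2-azadiene of oxazole 2 (C2=N3–C4=C5, raised in energy by the 5-methoxy group) should add across the electron-poor triple bond of 5 in a normal-demand [4+2] cycloaddition to give the 7-oxa-2-azabicyclo[2.2.1]heptadiene 6, which then undergoes retro-[4+2] cycloreversion with loss of acetonitrile (N3, C4 and its methyl) to the aromatic furan 7, so that the bonds from oxazole C5 and C2 to the alkyne become the C2–C3 and C4–C5 bonds of the later furanone. The closest known reaction type is the oxazole–alkyne Diels–Alder/retro-Diels–Alder furan synthesis, established for 5-alkoxyoxazoles with acetylenic esters and ketones, and β-bromo acetylenic carbonyl compounds are established dienophiles. The five-membered furan ring is closed by intermolecular [4+2] cycloaddition and released from the bicycle by extrusion of the nitrile; no lasting stereocentre is formed, since the two bridgehead centres of 6 are destroyed on aromatisation. The step needs regioselectivity: the bromine-bearing β-carbon of the ynone must bond to oxazole C2 and the acyl-bearing α-carbon to C5(OMe). This should be secured by the match of the largest HOMO coefficient of the 1-alkoxy-2-azadiene at C2 with the largest LUMO coefficient at the ynone β-carbon, the same bias that places acceptor groups next to the oxygenated carbon in pyridoxine-type oxazole cycloadditions. A slight excess of 2 should keep the deactivated push–pull furan 7 from acting as a diene towards residual 5.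

**Step 5**
Reactants: 7 1-(4-bromo-2-methoxy-5-methylfuran-3-yl)butan-1-one
Product: 11 (Z)-4-bromo-5-(bromomethylene)-3-butanoylfuran-2(5H)-one, via 5-bromo-5-methyl lactone 8 (not isolated), via 5-methylene lactone 9 (not isolated), via 5-bromo-5-(bromomethyl) lactone 10 (not isolated)
Conditions: Br2 (1.0 equiv), CH2Cl2, −78 °C; i-Pr2NEt (1.0 equiv), −78 to 0 °C; Br2 (1.0 equiv), −20 °C; i-Pr2NEt (1.1 equiv), 0 °C
Reagents that add atoms: bromine, BrBr
Why: Bromine should attack the methoxyfuran at C5 (ipso to methyl, conjugated with OMe) and bromide should demethylate the resulting lactonium ion (halogenative dealkylation of a 2-alkoxyfuran to a 5-bromobutenolide); base-induced dehydrobromination then gives the 5-methylene lactone, and a second bromine addition/dehydrobromination of the exocyclic enol-lactone alkene gives the bromomethylene, the Z isomer being favoured because the E isomer forces the vinylic bromine against the C4 bromine.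

**Step 6**
Reactants: 11 (Z)-4-bromo-5-(bromomethylene)-3-butanoylfuran-2(5H)-one
Product: 13 (R,Z)-4-bromo-5-(bromomethylene)-3-(1-hydroxybutyl)furan-2(5H)-one, via catechol borate ester 12 (not isolated)
Conditions: (S)-Me-CBS (0.2 equiv), catecholborane (1.5 equiv), PhMe, −78 °C; then pH 7 buffer
Reagents that add atoms: none
Why: Corey–Bakshi–Shibata reduction at −78 °C should give clean 1,2-reduction of the enone-type ketone, the (S)-oxazaborolidine treating the fully substituted ring alkenyl carbon as the large group and n-propyl as the small group, which by analogy with acetophenone and α-substituted enones delivers hydride to the face that gives the (R)-carbinol.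

**Step 7**
Reactants: 13 (R,Z)-4-bromo-5-(bromomethylene)-3-(1-hydroxybutyl)furan-2(5H)-one
Product: 14 (R)-1-[(Z)-4-bromo-5-(bromomethylene)-2-oxo-2,5-dihydrofuran-3-yl]butyl acetate
Conditions: Ac2O (1.5 equiv), Sc(OTf)3 (2 mol%), MeCN, −20 °C
Reagents that add atoms: acetic anhydride, CC(=O)OC(C)=O
Why: Lewis-acid-catalysed O-acetylation should proceed without breaking the carbinol C–O bond, so the configuration is retained, and it avoids nucleophilic amines that could add to the β-bromo enoate.

**Compound list**
1 | methyl N-acetyl-L-alaninate | C[C@H](NC(C)=O)C(=O)OC | starting material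
2 | 5-methoxy-2,4-dimethyloxazole | COc1oc(C)nc1C | intermediate
3 | hex-1-yn-3-ol (racemic) | CCCC(O)C#C | starting material
4 | 1-bromohex-1-yn-3-ol (racemic) | CCCC(O)C#CBr | intermediate
5 | 1-bromohex-1-yn-3-one | CCCC(=O)C#CBr | intermediate
6 | 1-(6-bromo-4-methoxy-1,3-dimethyl-7-oxa-2-azabicyclo[2.2.1]hepta-2,5-dien-5-yl)butan-1-one (racemic, not isolated) | CCCC(=O)C1=C(Br)C2(C)N=C(C)C1(OC)O2 | intermediate
7 | 1-(4-bromo-2-methoxy-5-methylfuran-3-yl)butan-1-one | CCCC(=O)c1c(OC)oc(C)c1Br | intermediate
8 | 4,5-dibromo-3-butanoyl-5-methylfuran-2(5H)-one (racemic, not isolated) | CCCC(=O)C1=C(Br)C(C)(Br)OC1=O | intermediate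
9 | 4-bromo-3-butanoyl-5-methylenefuran-2(5H)-one (not isolated) | CCCC(=O)C1=C(Br)C(=C)OC1=O | intermediate
10 | 4,5-dibromo-5-(bromomethyl)-3-butanoylfuran-2(5H)-one (racemic, not isolated) | CCCC(=O)C1=C(Br)C(Br)(CBr)OC1=O | intermediate
11 | (Z)-4-bromo-5-(bromomethylene)-3-butanoylfuran-2(5H)-one | CCCC(=O)C1=C(Br)/C(=C/Br)OC1=O | intermediate
12 | 2-{(R)-1-[(Z)-4-bromo-5-(bromomethylene)-2-oxo-2,5-dihydrofuran-3-yl]butoxy}-1,3,2-benzodioxaborole (not isolated) | CCC[C@@H](OB1Oc2ccccc2O1)C1=C(Br)/C(=C/Br)OC1=O | intermediate
13 | (R,Z)-4-bromo-5-(bromomethylene)-3-(1-hydroxybutyl)furan-2(5H)-one | CCC[C@@H](O)C1=C(Br)/C(=C/Br)OC1=O | intermediate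
14 | (R)-1-[(Z)-4-bromo-5-(bromomethylene)-2-oxo-2,5-dihydrofuran-3-yl]butyl acetate | CCC[C@@H](OC(C)=O)C1=C(Br)/C(=C/Br)OC1=O | target

**Step count and risks**
Total steps: 7. Longest linear sequence: 6 steps (steps 2 to 7, from hex-1-yn-3-ol 3).

Steps most likely to fail:

1. Step 4. The bromoalkyne may be consumed before cycloaddition, by addition–elimination of the oxazole nitrogen or C4 at the bromine-bearing carbon or by thermal oligomerisation, and the bond formation at the fully substituted termini may be slow. Fallback: the carbon–bromine bond is made after the cycloaddition instead. Setting out from 3, double deprotonation (n-BuLi, THF, −78 °C) and quenching with Bu3SnCl, with cleavage of the O–Sn bond on aqueous work-up, should give 1-(tributylstannyl)hex-1-yn-3-ol F1. Dess–Martin oxidation should give 1-(tributylstannyl)hex-1-yn-3-one F2. Heating F2 with oxazole 2 (PhMe, 110 °C) should give, through the stannylated oxazanorbornadiene adduct F3 and loss of acetonitrile, 1-[2-methoxy-5-methyl-4-(tributylstannyl)furan-3-yl]butan-1-one F4; stannylalkynes are known to survive oxazole Diels–Alder/retro-Diels–Alder conditions. Ipso-bromodestannylation (NBS, CH2Cl2, −78 °C) should then return to the route at furan 7.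

2. Step 5. The telescoped sequence may lose chemoselectivity: the butanoyl α-position may be brominated by bromine or tribromide during the slower addition to the electron-poor exocyclic alkene, over-bromination may occur, or the labile methylene lactone may oligomerise. Fallback: the second bromination is postponed until the ketone is gone. The sequence is stopped after the first bromination/elimination and 9 is isolated. Setting out from 9, the conditions of step 6 should give, through the catechol borate ester F5, (R)-4-bromo-3-(1-hydroxybutyl)-5-methylenefuran-2(5H)-one F6. The conditions of step 7 should give (R)-1-(4-bromo-5-methylene-2-oxo-2,5-dihydrofuran-3-yl)butyl acetate F7. Bromine addition (CH2Cl2, −40 °C) should give the 5-bromo-5-(bromomethyl) acetate F8 (mixture of C5 epimers), and dehydrobromination with i-Pr2NEt at 0 °C should return to the route at the target 14. This is the bromination/dehydrobromination known for 3-alkyl-5-methylene furanones.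

3. Step 6. Facial selectivity may be poor if the lactone carbonyl perturbs the binding of the ketone to the catalyst, and conjugate reduction with loss of the C4 bromine may compete. Fallback: resolution instead of asymmetric reduction. Setting out from 11, Luche reduction (NaBH4, CeCl3·7H2O, MeOH/THF, −78 °C) should give the racemic (Z)-4-bromo-5-(bromomethylene)-3-(1-hydroxybutyl)furan-2(5H)-one F9. Lipase-catalysed acetylation (Burkholderia cepacia lipase, vinyl acetate, MTBE, 30 °C) should acylate the (R)-enantiomer preferentially (Kazlauskas rule: ring as large group, n-propyl as medium group) and so return to the route directly at the target 14. The unreacted (S,Z)-4-bromo-5-(bromomethylene)-3-(1-hydroxybutyl)furan-2(5H)-one F10 can be recycled to 11 by Dess–Martin oxidation.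

**Further compounds**
F1 | step 4 | 1-(tributylstannyl)hex-1-yn-3-ol (racemic) | CCCC(O)C#C[Sn](CCCC)(CCCC)CCCC
F2 | step 4 | 1-(tributylstannyl)hex-1-yn-3-one | CCCC(=O)C#C[Sn](CCCC)(CCCC)CCCC
F3 | step 4 | 1-[4-methoxy-1,3-dimethyl-6-(tributylstannyl)-7-oxa-2-azabicyclo[2.2.1]hepta-2,5-dien-5-yl]butan-1-one (racemic, not isolated) | CCCC(=O)C1=C([Sn](CCCC)(CCCC)CCCC)C2(C)N=C(C)C1(OC)O2
F4 | step 4 | 1-[2-methoxy-5-methyl-4-(tributylstannyl)furan-3-yl]butan-1-one | CCCC(=O)c1c(OC)oc(C)c1[Sn](CCCC)(CCCC)CCCC
F5 | step 5 | 2-[(R)-1-(4-bromo-5-methylene-2-oxo-2,5-dihydrofuran-3-yl)butoxy]-1,3,2-benzodioxaborole (not isolated) | CCC[C@@H](OB1Oc2ccccc2O1)C1=C(Br)C(=C)OC1=O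
F6 | step 5 | (R)-4-bromo-3-(1-hydroxybutyl)-5-methylenefuran-2(5H)-one | CCC[C@@H](O)C1=C(Br)C(=C)OC1=O
F7 | step 5 | (R)-1-(4-bromo-5-methylene-2-oxo-2,5-dihydrofuran-3-yl)butyl acetate | CCC[C@@H](OC(C)=O)C1=C(Br)C(=C)OC1=O
F8 | step 5 | (1R)-1-[4,5-dibromo-5-(bromomethyl)-2-oxo-2,5-dihydrofuran-3-yl]butyl acetate (C5 epimers) | CCC[C@@H](OC(C)=O)C1=C(Br)C(Br)(CBr)OC1=O
F9 | step 6 | (Z)-4-bromo-5-(bromomethylene)-3-(1-hydroxybutyl)furan-2(5H)-one (racemic) | CCCC(O)C1=C(Br)/C(=C/Br)OC1=O
F10 | step 6 | (S,Z)-4-bromo-5-(bromomethylene)-3-(1-hydroxybutyl)furan-2(5H)-one | CCC[C@H](O)C1=C(Br)/C(=C/Br)OC1=O
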